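A flask cannot show more target than the starting material it has lost, so I follow one molecule that has left the starting material and ask its chance of having reached target by 15 min.

in all of them: starting material 0.082 M

|  | partner | remark | time |
|---|---|---|---|
| teal | 0.42 equiv | run made earlier |  |
| green | 1.7 equiv | run made earlier |  |
| ochre | 4.7 equiv | run made earlier |  |
| beta | 0.500 equiv |  | 15 min |
| zeta | 2.00 equiv |  | 15 min |
| eta | 1.00 equiv |  | 15 min |
| delta | 1.30 equiv |  | 15 min |
| theta | 6.00 equiv |  | 15 min |
| gamma | 0.660 equiv |  | 15 min |

- a reading or a percentage of target counts all its forms, free or not

- the flasks put in order of amount of target, in percent of the starting material charged, best first, at 15 min (beta / zeta / eta / delta / theta / gamma)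
- the amount of target, in percent of the starting material charged of the flask you put first, at 15 min
- the amount of target, in percent of the starting material charged of the flask you put last, at 15 min

- teal (time / min: target / %, starting material / %): 1.33: 0, 93; 2.50: 3, 88; 4.00: 0, 82; 8.00: 4, 62; 15.0: 9, 41
- green (time / min: target / %, starting material / %): 1.33: 1, 92; 2.50: 0, 87; 4.00: 5, 81; 8.00: 14, 65; 15.0: 34, 45
- ochre (time / min: target / %, starting material / %): 3.00: 4, 86; 6.00: 18, 71; 10.0: 31, 59; 12.0: 43, 53; 15.0: 50, 41

(each reading ± 2 percentage points)

I read the last row of each table. The starting material lost barely moves between runs: 59.0 % in teal, 55.0 % in green and 59.0 % in ochre, although partner goes from 0.42 equiv to 4.7 equiv. So I take the mean, 57.7 % of the charge, for each of the six flasks.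

Now I set the target column against that loss. The chance of having come through reads 15.3 % in teal, 61.8 % in green and 84.7 % in ochre. It climbs with partner but bends over, as if each further portion of partner acted on the molecules still waiting. I therefore let the chance of still waiting fall by equal factors per equivalent. Pooling the three runs gives 1.57 equiv, the even-odds charge: the partner charge at which a molecule lost by 15 min is as likely to be target as not.

The loss is taken as equal and the chance rises with charge, so my order simply follows partner. For theta I reckon 53.6 % and for beta 11.4 %.

The forecast gives theta > zeta > delta > eta > gamma > beta, with 53 % for theta and 11 % for beta, and holds of the starting material that “its loss does not depend on partner”.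

The flasks give theta > zeta > delta > eta > gamma > beta, with 49.8 % for theta and 14.2 % for beta.

    target ⇌ isomer of the product (K = 0.950, k = 0.00966 min⁻¹)
    partner → second intermediate (k = 1.28 min⁻¹)
    crystals ⇌ target, rate k3*(cs3 - [target]) while solid is left; crystals form when [target] > cs3 (solubility = 2.40 mM, k = 0.493 min⁻¹)
    open intermediate + second intermediate → target (k = 1.08 M⁻¹ min⁻¹)
    starting material → open intermediate (k = 0.0554 min⁻¹)

On zeta the even-odds charge gives 33.8 % against 36.7 %. In beta, my 11.4 % stands against 14.2 %; partner, the limiting reagent, is at 0 % of its own charge, while second intermediate, which it has become, stands at 0.0290 M. The wearing away of partner and the time allowed act together to hold beta low. Without the wearing away of partner, beta reaches 51.6 %, the larger effect of the two, and left until 150 min it reaches 47.5 %.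

The data were computed from invented constants; scatter was added.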